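Remark: atoms are numbered as in prostanoids (C1 = ester carbon, ring = C8–C12, C20 = chain end). TBS = tert-butyldimethylsilyl. 1-Bromooct-2-yne is taken as commercial. Compounds 4, 5, 7, 8, 9, 12 and 13 are racemic; for 12 and 13 the SMILES shows the enantiomer that is carried on.

## Analysis of the target

Compound 28 is a 2-iodocyclopent-2-enone (C9 ketone, C10 iodide, C10=C11). Its quaternary C12 carries a free tertiary hydroxyl and the (Z)-oct-2-enyl chain, and C8 carries the upper chain with the C7 acetate, the (5Z)-alkene and the methyl ester. The stereocentres C7 (S), C8 (R) and C12 (S) are contiguous; the two chains are trans on the ring, so C7 sits cis to the C12 hydroxyl. The β-acetoxy ketone loses acetic acid easily (E1cB to the cross-conjugated dienone), the C12 carbinol is a β-hydroxy ketone (retro-aldol under base), C8 is epimerisable, and the vinyl iodide and two (Z)-alkenes limit the reagents that can be used late. The hard part is an oxygenated quaternary carbon directly beside an aldol-type pair C7/C8: a real aldol at C8 would have to set two centres next to a quaternary carbon and would give a product that reverts easily. The route rests on one feature: C9(=O)–C8–C7(O) is an aldol array whose C8 is also bonded to C12. The C8–C12 bond can therefore be made by shifting C12 from C9 onto an epoxide carbon C8, which turns a cyclobutanol (C9–C10–C11–C12) into the cyclopentanone and sets C8 stereospecifically.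

## Retrosynthetic reasoning

28 ⇒ 27 ⇒ 26. The acetate C–O bond is cut last because the β-acetoxy ketone is the most fragile group. Diol 27 needs no protection at C12, since a tertiary hydroxyl is not acylated under simple anhydride–pyridine conditions. Diol 27 comes from bis-silyl ether 26 by acidic desilylation, so every basic step is run while both β-oxygens are silyl ethers, which are poor leaving groups.

26 ⇒ 25. The C10–I bond is cut by enone α-iodination. It is placed after the chain extension so that the vinyl iodide never meets a phosphorus ylide or an amide base.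

25 ⇒ 24 ⇒ 21 + 22. The C5=C6 alkene is cut by a Wittig reaction, the standard cis-olefination for prostanoid upper chains. The forward reaction must be Z-selective and must take the aldehyde of 21 in preference to the hindered enone without deprotonating C8.

21 ⇒ 20 ⇒ 19 ⇒ 17 ⇒ 16. These are adjustments of oxidation level and protection. The C6 aldehyde comes from the primary silyl ether of 19, and the C10=C11 alkene from ketone 17 by dehydrogenation through the kinetic C10 enolate. The dehydrogenation is placed before chain extension so that no ester competes for the base. Ketone 17 is the C7 silyl ether of 16.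

16 ⇒ 15 (key disconnection). The C8–C12 bond is cut and C12 is reattached to C9, giving epoxy cyclobutanol 15. This is preferred to an aldol cut at C7–C8 because the forward 1,2-shift is stereospecific at both ends (inversion at C8, retention at C12) and cannot revert. The forward step has to open the epoxide at C8 only and let C12, not C10, migrate.

15 ⇒ 14 ⇒ 13. The epoxide oxygen is removed to give (E)-allylic alcohol 13, so C7 and C8 come from one Sharpless epoxidation. An enantioselective α-hydroxylation of a cyclobutanone enol derivative has no close precedent, and a free α-hydroxy cyclobutanone can racemise through an achiral acylcyclopropanol (α-ketol shift). C12 is therefore brought in racemic, and the same epoxidation resolves it: reagent control turns the enantiomers of 13 into diastereomers, and 14 is the one kept. The cost is half of the material at that step; the gain is that no unprecedented asymmetric step is needed.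

13 ⇒ 12 ⇒ 9 + 10. The C8–C9 bond is cut to ketone 9 and the acetylide of 10. The three-carbon unit arrives unprotected at the right oxidation level, and trans-reduction of 12 gives the (E)-alkene with certainty.

9 ⇒ 8 ⇒ 6 ⇒ 5. The C12–O bond comes from Rubottom oxidation of the tetrasubstituted silyl enol ether 6, with the silyl group ending on the new oxygen. The lower chain is carried as an alkyne through this oxidation so that only the enol ether reacts; Lindlar reduction of 8 then gives the (Z)-alkene of 9.

5 ⇒ 2 + 3; 2 ⇒ 1. The C12–C13 bond is cut to the hydrazone 2 of cyclobutanone 1 and propargylic bromide 3. Hydrazone alkylation avoids the self-condensation of cyclobutanone enolates.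

## Alternatives that were turned down

Alternative 1: The C11–C12 bond of a 2-hydroxycyclopentanone is cut. In the forward direction a chiral triazolium-derived carbene turns the aldehyde of the achiral keto aldehyde A1 into an acyl-anion equivalent that adds to the C12 ketone, giving ketol A2 with C12 set by the catalyst.
- For: one catalytic step builds the ring and the quaternary carbinol from a cheap achiral chain. On control of C12 it is stronger than the chosen route, which secures C12 by a resolution.
- Against: A2 has its carbonyl on C11 and nothing on C8–C10. The target needs C9=O, C10=C11 with iodine, and the C7–C8 bond, so the carbonyl must be moved across the ring by several redox steps. C7 and C8 would then come from an aldol next to the quaternary centre, which is the unsolved problem. Both carbonyls of A1 are enolisable, and the catalyst must distinguish two similar methylene arms.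
- Comparison: the chosen strategy gives the ring with the correct oxidation pattern and all three centres correlated in one stereospecific shift, at the price of a resolution.

Alternative 2: The C12–O bond is cut by tying it to C6 as a lactone. Iodine with bicarbonate converts cyclopentene acid A3 into the cis-fused iodolactone A4; the carboxylate can only reach the alkene face on which the C8 arm sits and attacks the more substituted C12.
- For: the C12–O configuration is enforced by the tether, which is more secure than a migratory preference. The lactone is also a latent C6 aldehyde: lactol formation and Wittig reaction would build the upper chain while freeing the C12 hydroxyl, with no base-sensitive keto aldehyde. On that end game it is stronger than the chosen route.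
- Against: A3 must already contain C7, C8 and C9 on a trisubstituted cyclopentene, so the aldol-type C7/C8 problem is presupposed. C9 is a sacrificial centre, and the redox and protecting-group steps (iodide elimination, C9 oxidation, alkyne reduction, ether removal, C10 iodination) make the route longer.
- Comparison: the chosen strategy creates C7 and C8 from one epoxide and reaches the functionalised ring in ten steps, accepting a more delicate Wittig step.

Alternative 3: The C9–C10 bond is cut. [Rh(dppe)]2(BF4)2, a cationic monovalent rhodium precatalyst, inserts into the formyl C–H of 4-alkynal A5 and adds acyl and hydride trans across the C10≡C11 alkyne to give cyclopentenone A6.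
- For: the enone arrives in the ring-forming step, and the C10 silyl group can be exchanged for iodine by ipso substitution. This is stronger than dehydrogenation plus α-iodination.
- Against: A5 must hold C7, C8 and C12 in an open chain: a quaternary propargylic carbinol beside the α-centre of an aldehyde that is also β-oxygenated. That aldehyde is prone to epimerisation, β-elimination and decarbonylation at rhodium. Making the triad acyclically needs an aldol-type addition to an alkynyl ketone, and four different protecting groups and both side chains remain to be handled.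
- Comparison: the stereochemical burden moves into acyclic chemistry with more steps. The chosen strategy takes the triad from an epoxide and a stereospecific shift and pays with two standard ring-functionalisation steps.

Key step: step 10

## Route

Step 1
Reactants: 1 cyclobutanone
Product: 2 cyclobutanone N,N-dimethylhydrazone
Conditions: Me2NNH2, MgSO4, Et2O, rt
Reagents that add atoms: N,N-dimethylhydrazine CN(C)N
Why: Condensation gives the hydrazone, which allows clean mono-alkylation of cyclobutanone without the self-aldol reactions of its enolate.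

Step 2
Reactants: 2 cyclobutanone N,N-dimethylhydrazone; 3 1-bromooct-2-yne
Product: 5 2-(oct-2-yn-1-yl)cyclobutan-1-one (racemic), via alkylated hydrazone 4 (not isolated)
Conditions: LiN(iPr)2, THF, −78 → 0 °C; 3, −78 °C → rt; then aq. oxalic acid, Et2O, rt
Reagents that add atoms: water O
Why: Hydrazone (aza-enolate) alkylation: the lithium aza-enolate displaces bromide at the unhindered propargylic carbon by SN2, and mild acid hydrolysis of 4 returns the ketone. The centre formed at C12 is racemic and becomes trigonal in the next step.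

Step 3
Reactants: 5 2-(oct-2-yn-1-yl)cyclobutan-1-one
Product: 6 1-(tert-butyldimethylsilyloxy)-2-(oct-2-yn-1-yl)cyclobut-1-ene
Conditions: TBSOTf, Et3N, CH2Cl2, 0 °C → rt
Reagents that add atoms: tert-butyldimethylsilyl trifluoromethanesulfonate CC(C)(C)[Si](C)(C)OS(=O)(=O)C(F)(F)F
Why: Soft enolisation under equilibrating conditions should give the more substituted silyl enol ether. Both possible enol ethers are endocyclic cyclobutenes, so only alkyl substitution differentiates them, and it favours C9=C12.

Step 4
Reactants: 6 1-(tert-butyldimethylsilyloxy)-2-(oct-2-yn-1-yl)cyclobut-1-ene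
Product: 8 2-(tert-butyldimethylsilyloxy)-2-(oct-2-yn-1-yl)cyclobutan-1-one (racemic), via silyloxy epoxide 7 (not isolated)
Conditions: dimethyldioxirane, acetone/CH2Cl2, −40 °C → rt
Reagents that add atoms: dimethyldioxirane CC1(C)OO1
Why: Rubottom oxidation: the electron-rich enol ether is epoxidised much faster than the alkyne, the strained epoxide 7 opens to an oxocarbenium alkoxide, and a 1,4-silyl shift gives the α-silyloxy ketone. The neutral dioxirane does not cause Baeyer–Villiger oxidation of the cyclobutanone, and no free ketol is formed; the product is racemic at C12 by design.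

Step 5
Reactants: 8 2-(tert-butyldimethylsilyloxy)-2-(oct-2-yn-1-yl)cyclobutan-1-one
Product: 9 2-(tert-butyldimethylsilyloxy)-2-[(2Z)-oct-2-en-1-yl]cyclobutan-1-one (racemic)
Conditions: H2 (1 atm), Pd/CaCO3–Pb(OAc)2 (Lindlar catalyst), quinoline, EtOAc, rt
Reagents that add atoms: none
Why: Lindlar semi-hydrogenation: syn delivery of hydrogen on the poisoned palladium surface gives the (Z)-alkene C14=C15. The ketone and silyl ether are inert, and quinoline suppresses over-reduction.

Step 6
Reactants: 9 2-(tert-butyldimethylsilyloxy)-2-[(2Z)-oct-2-en-1-yl]cyclobutan-1-one; 10 propargyl alcohol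
Product: 12 (1R*,2S*)-2-(tert-butyldimethylsilyloxy)-1-(3-hydroxyprop-1-yn-1-yl)-2-[(2Z)-oct-2-en-1-yl]cyclobutan-1-ol (racemic), via dilithiated propargyl alcohol 11 (not isolated)
Conditions: 10, n-BuLi (2 equiv), THF, −78 → −20 °C; then 9, −78 → 0 °C; aq. NH4Cl
Reagents that add atoms: n-butyllithium CCCC[Li] (lithium of intermediate 11 only; only hydrogen is added to 12 beyond the two reactants)
Why: 1,2-Addition of a lithium acetylide to the strained cyclobutanone; the small nucleophile should approach anti to the electronegative silyloxy group (polar Felkin–Anh), placing the new hydroxyl cis to it. C9 is a temporary centre that becomes the carbonyl carbon in step 10, so its configuration does not reach the target; the major epimer is carried on.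

Step 7
Reactants: 12 (1R*,2S*)-2-(tert-butyldimethylsilyloxy)-1-(3-hydroxyprop-1-yn-1-yl)-2-[(2Z)-oct-2-en-1-yl]cyclobutan-1-ol
Product: 13 (1R*,2S*)-2-(tert-butyldimethylsilyloxy)-1-[(1E)-3-hydroxyprop-1-en-1-yl]-2-[(2Z)-oct-2-en-1-yl]cyclobutan-1-ol (racemic)
Conditions: NaAlH2(OCH2CH2OMe)2, THF, 0 °C → rt; aq. Rochelle salt
Reagents that add atoms: none
Why: Alkoxide-directed trans-hydroalumination of the propargylic diol gives only the (E)-alkene C7=C8 needed for a trans epoxide. The isolated (Z)-alkene and the tertiary silyl ether are not touched by the aluminium hydride.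

Step 8
Reactants: 13 (1R*,2S*)-2-(tert-butyldimethylsilyloxy)-1-[(1E)-3-hydroxyprop-1-en-1-yl]-2-[(2Z)-oct-2-en-1-yl]cyclobutan-1-ol
Product: 14 (1R,2S)-2-(tert-butyldimethylsilyloxy)-1-[(2R,3S)-3-(hydroxymethyl)oxiran-2-yl]-2-[(2Z)-oct-2-en-1-yl]cyclobutan-1-ol
Conditions: Ti(OiPr)4 (0.3 equiv), L-(+)-diethyl tartrate (0.36 equiv), t-BuOOH, 4 Å MS, CH2Cl2, −20 °C; chromatographic separation of the two diastereomers
Reagents that add atoms: tert-butyl hydroperoxide CC(C)(C)OO
Why: Sharpless asymmetric epoxidation of the primary (E)-allylic alcohol: with L-(+)-tartrate, reagent control should deliver oxygen to the face that gives the (2R,3S)-oxirane (C7 S, C8 R) in both enantiomers of 13, which therefore become two diastereomers. The one formed from (1R,2S)-13 is 14 and is isolated; this fixes C7, the configuration from which C8 will invert, and by selection the absolute configuration of C12.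

Step 9
Reactants: 14 (1R,2S)-2-(tert-butyldimethylsilyloxy)-1-[(2R,3S)-3-(hydroxymethyl)oxiran-2-yl]-2-[(2Z)-oct-2-en-1-yl]cyclobutan-1-ol
Product: 15 (1R,2S)-2-(tert-butyldimethylsilyloxy)-1-[(2R,3S)-3-(tert-butyldimethylsilyloxymethyl)oxiran-2-yl]-2-[(2Z)-oct-2-en-1-yl]cyclobutan-1-ol
Conditions: TBSCl, imidazole, CH2Cl2, 0 °C
Reagents that add atoms: tert-butyldimethylsilyl chloride CC(C)(C)[Si](C)(C)Cl
Why: Selective silylation of the primary hydroxyl. The tertiary C9 hydroxyl is too hindered for the silyl chloride and stays free, as the rearrangement requires.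

Step 10
Reactants: 15 (1R,2S)-2-(tert-butyldimethylsilyloxy)-1-[(2R,3S)-3-(tert-butyldimethylsilyloxymethyl)oxiran-2-yl]-2-[(2Z)-oct-2-en-1-yl]cyclobutan-1-ol
Product: 16 (2R,3S)-3-(tert-butyldimethylsilyloxy)-2-[(1R)-2-(tert-butyldimethylsilyloxy)-1-hydroxyethyl]-3-[(2Z)-oct-2-en-1-yl]cyclopentan-1-one
Conditions: ZnBr2, CH2Cl2, 0 °C → rt
Reagents that add atoms: none
Why: ZnBr2 binds the epoxide oxygen and the neighbouring C9 hydroxyl and polarises the C8–O bond; as it breaks, the ring bond C9–C12 lying antiperiplanar to it shifts from C9 to C8 while C9–O becomes the carbonyl, so the step is a semipinacol 1,2-shift without a free cation. The closest known reaction type is the Lewis-acid rearrangement of 2,3-epoxy tertiary alcohols to β-hydroxy ketones, including the expansion of 1-(oxiranyl)cyclobutanols to 2-(1-hydroxyalkyl)cyclopentanones. The ring C8–C12 is closed by ring expansion (C8 is inserted into the C9–C12 bond of the cyclobutane), not by cyclisation of a chain, and relief of four-ring strain together with C=O formation drives it. The new stereocentre C8 is formed with inversion, because C12 arrives on the face opposite to the departing epoxide oxygen, so its R configuration follows from the (8R)-epoxide carbon; C12 migrates with retention and C7 keeps its C–O bond, so the whole 7,8,12 triad is read off from 15. Two selectivities are needed: opening at C8 rather than C7, secured because only C8 is attached to the carbinol carbon that supplies the migrating bond and because the silyloxymethyl group deactivates C7 inductively; and migration of C12 rather than C10, which rests on the better ability of the tertiary, oxygen-bearing carbon to carry positive charge in the bridged transition state. The configuration at C9 does not matter, since rotation about C8–C9 places C9–C12 anti to C8–O in either epimer and C9 becomes trigonal. The silyl ethers should survive the mild zinc Lewis acid, and the β-hydroxy ketone formed is not exposed to base.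

Step 11
Reactants: 16 (2R,3S)-3-(tert-butyldimethylsilyloxy)-2-[(1R)-2-(tert-butyldimethylsilyloxy)-1-hydroxyethyl]-3-[(2Z)-oct-2-en-1-yl]cyclopentan-1-one
Product: 17 (2R,3S)-2-[(1R)-1,2-bis(tert-butyldimethylsilyloxy)ethyl]-3-(tert-butyldimethylsilyloxy)-3-[(2Z)-oct-2-en-1-yl]cyclopentan-1-one
Conditions: TBSOTf, 2,6-lutidine, CH2Cl2, −78 °C
Reagents that add atoms: tert-butyldimethylsilyl trifluoromethanesulfonate CC(C)(C)[Si](C)(C)OS(=O)(=O)C(F)(F)F
Why: Silylation of the hindered secondary C7 hydroxyl with the silyl triflate at low temperature. 2,6-Lutidine is too weak a base to enolise the ketone, so C8 is not epimerised and nothing is eliminated.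

Step 12
Reactants: 17 (2R,3S)-2-[(1R)-1,2-bis(tert-butyldimethylsilyloxy)ethyl]-3-(tert-butyldimethylsilyloxy)-3-[(2Z)-oct-2-en-1-yl]cyclopentan-1-one
Product: 19 (4R,5R)-5-[(1R)-1,2-bis(tert-butyldimethylsilyloxy)ethyl]-4-(tert-butyldimethylsilyloxy)-4-[(2Z)-oct-2-en-1-yl]cyclopent-2-en-1-one, via trimethylsilyl enol ether 18 (not isolated)
Conditions: LiN(iPr)2, Me3SiCl, THF, −78 °C; then Pd(OAc)2, MeCN, rt
Reagents that add atoms: chlorotrimethylsilane C[Si](C)(C)Cl (silyl group of intermediate 18 only)
Why: Saegusa–Ito dehydrogenation: kinetic deprotonation occurs at the unhindered C10 methylene (C8–H is flanked by the quaternary C12 and the branched C7), the enolate is trapped as 18, and divalent palladium acetate gives the α-palladated ketone, which undergoes β-hydride elimination to the C10=C11 enone. The C10 enolate has no β-leaving group, so the silyloxy groups at C7 and C12 are not lost.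

Step 13
Reactants: 19 (4R,5R)-5-[(1R)-1,2-bis(tert-butyldimethylsilyloxy)ethyl]-4-(tert-butyldimethylsilyloxy)-4-[(2Z)-oct-2-en-1-yl]cyclopent-2-en-1-one
Product: 20 (4R,5R)-4-(tert-butyldimethylsilyloxy)-5-[(1R)-1-(tert-butyldimethylsilyloxy)-2-hydroxyethyl]-4-[(2Z)-oct-2-en-1-yl]cyclopent-2-en-1-one
Conditions: HF·pyridine, pyridine, THF, 0 °C
Reagents that add atoms: none
Why: Buffered HF·pyridine should cleave the unhindered primary silyl ether much faster than the secondary (C7) and tertiary (C12) ones, exposing only the C6 hydroxyl.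

Step 14
Reactants: 20 (4R,5R)-4-(tert-butyldimethylsilyloxy)-5-[(1R)-1-(tert-butyldimethylsilyloxy)-2-hydroxyethyl]-4-[(2Z)-oct-2-en-1-yl]cyclopent-2-en-1-one
Product: 21 (2R)-2-(tert-butyldimethylsilyloxy)-2-[(1R,2R)-2-(tert-butyldimethylsilyloxy)-2-[(2Z)-oct-2-en-1-yl]-5-oxocyclopent-3-en-1-yl]acetaldehyde
Conditions: Dess–Martin periodinane, pyridine, CH2Cl2, 0 °C → rt
Reagents that add atoms: none
Why: Dess–Martin oxidation under buffered, non-basic conditions gives the α-silyloxy aldehyde without epimerising C7 or triggering β-elimination. The aldehyde is used at once.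

Step 15
Reactants: 21 (2R)-2-(tert-butyldimethylsilyloxy)-2-[(1R,2R)-2-(tert-butyldimethylsilyloxy)-2-[(2Z)-oct-2-en-1-yl]-5-oxocyclopent-3-en-1-yl]acetaldehyde; 22 (4-carboxybutyl)triphenylphosphonium bromide
Product: 24 (5Z,7S)-7-(tert-butyldimethylsilyloxy)-7-[(1R,2R)-2-(tert-butyldimethylsilyloxy)-2-[(2Z)-oct-2-en-1-yl]-5-oxocyclopent-3-en-1-yl]hept-5-enoic acid, via phosphorus ylide 23 (not isolated)
Conditions: 22, NaN(SiMe3)2 (2 equiv per 22), THF, 0 °C → rt; then 21, −78 → −20 °C; pH 5 phosphate buffer
Reagents that add atoms: sodium bis(trimethylsilyl)amide C[Si](C)(C)[N-][Si](C)(C)C.[Na+] (sodium of intermediate 23 only)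
Why: Wittig olefination with a non-stabilised, lithium-free ylide proceeds through the kinetic cis-oxaphosphetane and gives the (5Z)-alkene. At −78 °C the aldehyde should react much faster than the hindered enone carbonyl or the hindered C8–H, and the C7 silyl ether is a poor leaving group for E1cB elimination.

Step 16
Reactants: 24 (5Z,7S)-7-(tert-butyldimethylsilyloxy)-7-[(1R,2R)-2-(tert-butyldimethylsilyloxy)-2-[(2Z)-oct-2-en-1-yl]-5-oxocyclopent-3-en-1-yl]hept-5-enoic acid
Product: 25 methyl (5Z,7S)-7-(tert-butyldimethylsilyloxy)-7-[(1R,2R)-2-(tert-butyldimethylsilyloxy)-2-[(2Z)-oct-2-en-1-yl]-5-oxocyclopent-3-en-1-yl]hept-5-enoate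
Conditions: Me3SiCHN2, MeOH/toluene, 0 °C
Reagents that add atoms: trimethylsilyldiazomethane C[Si](C)(C)C=[N+]=[N-] (source of the ester methyl carbon)
Why: Methylation of the acid with the silyl diazomethane in methanol is fast and neutral, so the base-sensitive β-silyloxy enone never meets carbonate or alkoxide.

Step 17
Reactants: 25 methyl (5Z,7S)-7-(tert-butyldimethylsilyloxy)-7-[(1R,2R)-2-(tert-butyldimethylsilyloxy)-2-[(2Z)-oct-2-en-1-yl]-5-oxocyclopent-3-en-1-yl]hept-5-enoate
Product: 26 methyl (5Z,7S)-7-(tert-butyldimethylsilyloxy)-7-[(1R,2S)-2-(tert-butyldimethylsilyloxy)-4-iodo-2-[(2Z)-oct-2-en-1-yl]-5-oxocyclopent-3-en-1-yl]hept-5-enoate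
Conditions: I2, pyridine/CH2Cl2, 0 °C → rt, dark
Reagents that add atoms: iodine II
Why: Johnson α-iodination of the enone: pyridine adds to C11, the resulting enolate is iodinated at C10, and pyridine is expelled. C10 is the only α-vinylic position, and the silyl-protected β-oxygens do not eliminate under the weakly basic conditions (the C12 descriptor changes from R to S only because iodine changes the priorities).

Step 18
Reactants: 26 methyl (5Z,7S)-7-(tert-butyldimethylsilyloxy)-7-[(1R,2S)-2-(tert-butyldimethylsilyloxy)-4-iodo-2-[(2Z)-oct-2-en-1-yl]-5-oxocyclopent-3-en-1-yl]hept-5-enoate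
Product: 27 methyl (5Z,7S)-7-hydroxy-7-[(1R,2S)-2-hydroxy-4-iodo-2-[(2Z)-oct-2-en-1-yl]-5-oxocyclopent-3-en-1-yl]hept-5-enoate
Conditions: 48% aq. HF, MeCN, 0 °C → rt
Reagents that add atoms: none
Why: Aqueous HF in acetonitrile removes both the secondary and the hindered tertiary silyl ether under acidic conditions. These leave the methyl ester and vinyl iodide intact and, with no base present, do not open the β-hydroxy ketone by retro-aldol.

Step 19
Reactants: 27 methyl (5Z,7S)-7-hydroxy-7-[(1R,2S)-2-hydroxy-4-iodo-2-[(2Z)-oct-2-en-1-yl]-5-oxocyclopent-3-en-1-yl]hept-5-enoate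
Product: 28 methyl (5Z,7S)-7-acetoxy-7-[(1R,2S)-2-hydroxy-4-iodo-2-[(2Z)-oct-2-en-1-yl]-5-oxocyclopent-3-en-1-yl]hept-5-enoate (7-acetoxy-7,8-dihydroiodovulone I)
Conditions: Ac2O, pyridine, CH2Cl2, 0 °C
Reagents that add atoms: acetic anhydride CC(=O)OC(C)=O
Why: Acetylation with anhydride and pyridine is selective for the secondary C7 hydroxyl, because the tertiary C12 hydroxyl does not react without an acyl-transfer catalyst. Low temperature and the weak base should keep the β-acetoxy ketone from losing acetic acid.

## Compound list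

1 | cyclobutanone | O=C1CCC1 | starting material
2 | cyclobutanone N,N-dimethylhydrazone | CN(C)N=C1CCC1 | intermediate
3 | 1-bromooct-2-yne | CCCCCC#CCBr | starting material
4 | 2-(oct-2-yn-1-yl)cyclobutanone N,N-dimethylhydrazone (racemic) | CCCCCC#CCC1CCC1=NN(C)C | intermediate (not isolated)
5 | 2-(oct-2-yn-1-yl)cyclobutan-1-one (racemic) | CCCCCC#CCC1CCC1=O | intermediate
6 | 1-(tert-butyldimethylsilyloxy)-2-(oct-2-yn-1-yl)cyclobut-1-ene | CCCCCC#CCC1=C(O[Si](C)(C)C(C)(C)C)CC1 | intermediate
7 | 1-(tert-butyldimethylsilyloxy)-4-(oct-2-yn-1-yl)-5-oxabicyclo[2.1.0]pentane (racemic) | CCCCCC#CCC12CCC1(O2)O[Si](C)(C)C(C)(C)C | intermediate (not isolated)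
8 | 2-(tert-butyldimethylsilyloxy)-2-(oct-2-yn-1-yl)cyclobutan-1-one (racemic) | CCCCCC#CCC1(O[Si](C)(C)C(C)(C)C)CCC1=O | intermediate
9 | 2-(tert-butyldimethylsilyloxy)-2-[(2Z)-oct-2-en-1-yl]cyclobutan-1-one (racemic) | CCCCC/C=C\CC1(O[Si](C)(C)C(C)(C)C)CCC1=O | intermediate
10 | propargyl alcohol | C#CCO | starting material
11 | dilithiated propargyl alcohol (lithium 3-lithioprop-2-yn-1-olate) | [Li]C#CCO[Li] | intermediate (not isolated)
12 | (1R*,2S*)-2-(tert-butyldimethylsilyloxy)-1-(3-hydroxyprop-1-yn-1-yl)-2-[(2Z)-oct-2-en-1-yl]cyclobutan-1-ol (racemic; (1R,2S) enantiomer drawn) | CCCCC/C=C\C[C@@]1(O[Si](C)(C)C(C)(C)C)CC[C@@]1(O)C#CCO | intermediate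
13 | (1R*,2S*)-2-(tert-butyldimethylsilyloxy)-1-[(1E)-3-hydroxyprop-1-en-1-yl]-2-[(2Z)-oct-2-en-1-yl]cyclobutan-1-ol (racemic; (1R,2S) enantiomer drawn) | CCCCC/C=C\C[C@@]1(O[Si](C)(C)C(C)(C)C)CC[C@@]1(O)/C=C/CO | intermediate
14 | (1R,2S)-2-(tert-butyldimethylsilyloxy)-1-[(2R,3S)-3-(hydroxymethyl)oxiran-2-yl]-2-[(2Z)-oct-2-en-1-yl]cyclobutan-1-ol | CCCCC/C=C\C[C@@]1(O[Si](C)(C)C(C)(C)C)CC[C@@]1(O)[C@@H]2O[C@H]2CO | intermediate
15 | (1R,2S)-2-(tert-butyldimethylsilyloxy)-1-[(2R,3S)-3-(tert-butyldimethylsilyloxymethyl)oxiran-2-yl]-2-[(2Z)-oct-2-en-1-yl]cyclobutan-1-ol | CCCCC/C=C\C[C@@]1(O[Si](C)(C)C(C)(C)C)CC[C@@]1(O)[C@@H]2O[C@H]2CO[Si](C)(C)C(C)(C)C | intermediate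
16 | (2R,3S)-3-(tert-butyldimethylsilyloxy)-2-[(1R)-2-(tert-butyldimethylsilyloxy)-1-hydroxyethyl]-3-[(2Z)-oct-2-en-1-yl]cyclopentan-1-one | CCCCC/C=C\C[C@@]1(O[Si](C)(C)C(C)(C)C)CCC(=O)[C@@H]1[C@H](CO[Si](C)(C)C(C)(C)C)O | intermediate
17 | (2R,3S)-2-[(1R)-1,2-bis(tert-butyldimethylsilyloxy)ethyl]-3-(tert-butyldimethylsilyloxy)-3-[(2Z)-oct-2-en-1-yl]cyclopentan-1-one | CCCCC/C=C\C[C@@]1(O[Si](C)(C)C(C)(C)C)CCC(=O)[C@@H]1[C@H](CO[Si](C)(C)C(C)(C)C)O[Si](C)(C)C(C)(C)C | intermediate
18 | C9 trimethylsilyl enol ether of 17 (C9=C10) | CCCCC/C=C\C[C@@]1(O[Si](C)(C)C(C)(C)C)CC=C(O[Si](C)(C)C)[C@@H]1[C@H](CO[Si](C)(C)C(C)(C)C)O[Si](C)(C)C(C)(C)C | intermediate (not isolated)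
19 | (4R,5R)-5-[(1R)-1,2-bis(tert-butyldimethylsilyloxy)ethyl]-4-(tert-butyldimethylsilyloxy)-4-[(2Z)-oct-2-en-1-yl]cyclopent-2-en-1-one | CCCCC/C=C\C[C@@]1(O[Si](C)(C)C(C)(C)C)C=CC(=O)[C@@H]1[C@H](CO[Si](C)(C)C(C)(C)C)O[Si](C)(C)C(C)(C)C | intermediate
20 | (4R,5R)-4-(tert-butyldimethylsilyloxy)-5-[(1R)-1-(tert-butyldimethylsilyloxy)-2-hydroxyethyl]-4-[(2Z)-oct-2-en-1-yl]cyclopent-2-en-1-one | CCCCC/C=C\C[C@@]1(O[Si](C)(C)C(C)(C)C)C=CC(=O)[C@@H]1[C@H](CO)O[Si](C)(C)C(C)(C)C | intermediate
21 | (2R)-2-(tert-butyldimethylsilyloxy)-2-[(1R,2R)-2-(tert-butyldimethylsilyloxy)-2-[(2Z)-oct-2-en-1-yl]-5-oxocyclopent-3-en-1-yl]acetaldehyde | CCCCC/C=C\C[C@@]1(O[Si](C)(C)C(C)(C)C)C=CC(=O)[C@@H]1[C@H](C=O)O[Si](C)(C)C(C)(C)C | intermediate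
22 | (4-carboxybutyl)triphenylphosphonium bromide | OC(=O)CCCC[P+](c1ccccc1)(c1ccccc1)c1ccccc1.[Br-] | starting material
23 | sodium 5-(triphenylphosphoranylidene)pentanoate | [Na+].[O-]C(=O)CCCC=P(c1ccccc1)(c1ccccc1)c1ccccc1 | intermediate (not isolated)
24 | (5Z,7S)-7-(tert-butyldimethylsilyloxy)-7-[(1R,2R)-2-(tert-butyldimethylsilyloxy)-2-[(2Z)-oct-2-en-1-yl]-5-oxocyclopent-3-en-1-yl]hept-5-enoic acid | CCCCC/C=C\C[C@@]1(O[Si](C)(C)C(C)(C)C)C=CC(=O)[C@@H]1[C@H](/C=C\CCCC(=O)O)O[Si](C)(C)C(C)(C)C | intermediate
25 | methyl (5Z,7S)-7-(tert-butyldimethylsilyloxy)-7-[(1R,2R)-2-(tert-butyldimethylsilyloxy)-2-[(2Z)-oct-2-en-1-yl]-5-oxocyclopent-3-en-1-yl]hept-5-enoate | CCCCC/C=C\C[C@@]1(O[Si](C)(C)C(C)(C)C)C=CC(=O)[C@@H]1[C@H](/C=C\CCCC(=O)OC)O[Si](C)(C)C(C)(C)C | intermediate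
26 | methyl (5Z,7S)-7-(tert-butyldimethylsilyloxy)-7-[(1R,2S)-2-(tert-butyldimethylsilyloxy)-4-iodo-2-[(2Z)-oct-2-en-1-yl]-5-oxocyclopent-3-en-1-yl]hept-5-enoate | CCCCC/C=C\C[C@@]1(O[Si](C)(C)C(C)(C)C)C=C(I)C(=O)[C@@H]1[C@H](/C=C\CCCC(=O)OC)O[Si](C)(C)C(C)(C)C | intermediate
27 | methyl (5Z,7S)-7-hydroxy-7-[(1R,2S)-2-hydroxy-4-iodo-2-[(2Z)-oct-2-en-1-yl]-5-oxocyclopent-3-en-1-yl]hept-5-enoate | CCCCC/C=C\C[C@@]1(O)C=C(I)C(=O)[C@@H]1[C@H](/C=C\CCCC(=O)OC)O | intermediate
28 | methyl (5Z,7S)-7-acetoxy-7-[(1R,2S)-2-hydroxy-4-iodo-2-[(2Z)-oct-2-en-1-yl]-5-oxocyclopent-3-en-1-yl]hept-5-enoate (7-acetoxy-7,8-dihydroiodovulone I) | CCCCC/C=C\C[C@@]1(O)C=C(I)C(=O)[C@@H]1[C@H](/C=C\CCCC(=O)OC)OC(C)=O | target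

## Step count and least certain steps

Total: 19 steps. Longest linear sequence: 19 steps (1 → 28); compounds 3, 10 and 22 are bought.

Stereocentres: C7 is set in step 8. C8 is set as the epoxide carbon in step 8 and inverted in step 10. C12 is made racemic in step 4, selected in step 8 and migrates with retention in step 10. The (14Z)-alkene is set in step 5 and the (5Z)-alkene in step 15.

Step 10 (key step). The main risk is competing migration of the C10 methylene, which would give the regioisomeric cyclopentanone. Bromide opening of the epoxide, or ionisation before the shift, could also erode yield and stereospecificity, and the zinc halide could remove a silyl group. Fallback: setting out from 15, the C9 hydroxyl is silylated with N-(trimethylsilyl)imidazole to give the C9 trimethylsilyl ether F1. This is rearranged with TiCl4 in CH2Cl2 at −78 °C (the rearrangement of epoxy silyl ethers to aldols), where the silyloxy group pushes harder and no chelated zinc halide is involved. Aqueous work-up removes the trimethylsilyl group, and the route is rejoined at 16.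

Step 8. Reagent control may be incomplete on one enantiomer of 13, which would lower the enantiomeric purity of 14, and the two diastereomeric epoxy diols may co-elute. By design the step also discards the half of the material with the wrong C12 configuration. Fallback: setting out from 13, the unseparated mixture of 14 and the diastereomeric epoxy diol F2 is silylated to 15 and the diastereomeric bis-silyl ether F3, and the mixture is rearranged with ZnBr2. The products 16 and the C12-epimeric cyclopentanone F4 have trans and cis chains on the ring and should differ more in shape and polarity. They are separated there, rejoining at 16.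

Step 4. Any less substituted enol ether from step 3 would be oxidised at the wrong carbon. The strained silyloxy epoxide may also open along other paths (loss of the silyl group, ring contraction). Fallback: setting out from 6, the enol ether is dihydroxylated with catalytic OsO4 and N-methylmorpholine N-oxide in aqueous acetone. This passes through an osmate ester instead of the bicyclic epoxide and gives the free ketol 2-hydroxy-2-(oct-2-yn-1-yl)cyclobutan-1-one F5. F5 is silylated at once (TBSOTf, 2,6-lutidine, −78 °C) to rejoin at 8. The material is racemic at this stage, so reversible α-ketol ring contraction of F5 can cost yield but not stereochemical integrity.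

Step 15. The basic ylide may deprotonate C8, followed by E1cB loss of the C7 silyloxy group. It may also epimerise the α-silyloxy aldehyde at C7 or add to the enone. Fallback: setting out from 17, the upper chain is built before the dehydrogenation. Selective primary desilylation (HF·pyridine) gives the saturated primary alcohol F6, Dess–Martin oxidation gives the saturated aldehyde F7, the same Wittig reaction gives the saturated acid F8, and methylation gives the saturated methyl ester F9. In these saturated ketones the accessible acidic protons are at C10, and their removal gives an enolate that cannot eliminate. Saegusa–Ito dehydrogenation then follows: LiN(SiMe3)2 and Me3SiCl, which should spare the ester, give the trimethylsilyl enol ether F10, and Pd(OAc)2 rejoins the route at 25.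

Step 19. Pyridine may induce loss of acetic acid from the β-acetoxy ketone to give the cross-conjugated dienone. Acetylation of the hindered C7 hydroxyl may also be slow enough to call for a stronger acyl-transfer base, which would make elimination worse. Fallback: setting out from 26, only the secondary silyl ether is removed (HF·pyridine, pyridine, THF, 0 °C) to give the C7 alcohol F11. F11 is acetylated without base (Ac2O, catalytic Sc(OTf)3, MeCN, −20 °C) to the C7 acetate C12 silyl ether F12; C12 is still silylated, so selectivity is not an issue. Aqueous HF in acetonitrile then gives 28 under acidic conditions.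

## Further compounds

F1 | step 10 | (1R,2S)-2-(tert-butyldimethylsilyloxy)-1-[(2R,3S)-3-(tert-butyldimethylsilyloxymethyl)oxiran-2-yl]-2-[(2Z)-oct-2-en-1-yl]-1-(trimethylsilyloxy)cyclobutane | CCCCC/C=C\C[C@@]1(O[Si](C)(C)C(C)(C)C)CC[C@@]1(O[Si](C)(C)C)[C@@H]2O[C@H]2CO[Si](C)(C)C(C)(C)C
F2 | step 8 | (1S,2R)-2-(tert-butyldimethylsilyloxy)-1-[(2R,3S)-3-(hydroxymethyl)oxiran-2-yl]-2-[(2Z)-oct-2-en-1-yl]cyclobutan-1-ol | CCCCC/C=C\C[C@]1(O[Si](C)(C)C(C)(C)C)CC[C@]1(O)[C@@H]2O[C@H]2CO
F3 | step 8 | (1S,2R)-2-(tert-butyldimethylsilyloxy)-1-[(2R,3S)-3-(tert-butyldimethylsilyloxymethyl)oxiran-2-yl]-2-[(2Z)-oct-2-en-1-yl]cyclobutan-1-ol | CCCCC/C=C\C[C@]1(O[Si](C)(C)C(C)(C)C)CC[C@]1(O)[C@@H]2O[C@H]2CO[Si](C)(C)C(C)(C)C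
F4 | step 8 | (2R,3R)-3-(tert-butyldimethylsilyloxy)-2-[(1R)-2-(tert-butyldimethylsilyloxy)-1-hydroxyethyl]-3-[(2Z)-oct-2-en-1-yl]cyclopentan-1-one (C12 epimer of 16) | CCCCC/C=C\C[C@]1(O[Si](C)(C)C(C)(C)C)CCC(=O)[C@@H]1[C@H](CO[Si](C)(C)C(C)(C)C)O
F5 | step 4 | 2-hydroxy-2-(oct-2-yn-1-yl)cyclobutan-1-one (racemic) | CCCCCC#CCC1(O)CCC1=O
F6 | step 15 | (2R,3S)-3-(tert-butyldimethylsilyloxy)-2-[(1R)-1-(tert-butyldimethylsilyloxy)-2-hydroxyethyl]-3-[(2Z)-oct-2-en-1-yl]cyclopentan-1-one | CCCCC/C=C\C[C@@]1(O[Si](C)(C)C(C)(C)C)CCC(=O)[C@@H]1[C@H](CO)O[Si](C)(C)C(C)(C)C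
F7 | step 15 | (2R)-2-(tert-butyldimethylsilyloxy)-2-[(1R,2S)-2-(tert-butyldimethylsilyloxy)-2-[(2Z)-oct-2-en-1-yl]-5-oxocyclopentyl]acetaldehyde | CCCCC/C=C\C[C@@]1(O[Si](C)(C)C(C)(C)C)CCC(=O)[C@@H]1[C@H](C=O)O[Si](C)(C)C(C)(C)C
F8 | step 15 | (5Z,7S)-7-(tert-butyldimethylsilyloxy)-7-[(1R,2S)-2-(tert-butyldimethylsilyloxy)-2-[(2Z)-oct-2-en-1-yl]-5-oxocyclopentyl]hept-5-enoic acid | CCCCC/C=C\C[C@@]1(O[Si](C)(C)C(C)(C)C)CCC(=O)[C@@H]1[C@H](/C=C\CCCC(=O)O)O[Si](C)(C)C(C)(C)C
F9 | step 15 | methyl (5Z,7S)-7-(tert-butyldimethylsilyloxy)-7-[(1R,2S)-2-(tert-butyldimethylsilyloxy)-2-[(2Z)-oct-2-en-1-yl]-5-oxocyclopentyl]hept-5-enoate | CCCCC/C=C\C[C@@]1(O[Si](C)(C)C(C)(C)C)CCC(=O)[C@@H]1[C@H](/C=C\CCCC(=O)OC)O[Si](C)(C)C(C)(C)C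
F10 | step 15 | C9 trimethylsilyl enol ether of F9 (C9=C10) | CCCCC/C=C\C[C@@]1(O[Si](C)(C)C(C)(C)C)CC=C(O[Si](C)(C)C)[C@@H]1[C@H](/C=C\CCCC(=O)OC)O[Si](C)(C)C(C)(C)C
F11 | step 19 | methyl (5Z,7S)-7-hydroxy-7-[(1R,2S)-2-(tert-butyldimethylsilyloxy)-4-iodo-2-[(2Z)-oct-2-en-1-yl]-5-oxocyclopent-3-en-1-yl]hept-5-enoate | CCCCC/C=C\C[C@@]1(O[Si](C)(C)C(C)(C)C)C=C(I)C(=O)[C@@H]1[C@H](/C=C\CCCC(=O)OC)O
F12 | step 19 | methyl (5Z,7S)-7-acetoxy-7-[(1R,2S)-2-(tert-butyldimethylsilyloxy)-4-iodo-2-[(2Z)-oct-2-en-1-yl]-5-oxocyclopent-3-en-1-yl]hept-5-enoate | CCCCC/C=C\C[C@@]1(O[Si](C)(C)C(C)(C)C)C=C(I)C(=O)[C@@H]1[C@H](/C=C\CCCC(=O)OC)OC(C)=O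
A1 | alternative 1 | 7,7-dimethoxy-5-oxoheptanal | COC(OC)CC(=O)CCCC=O
A2 | alternative 1 | (R)-2-(2,2-dimethoxyethyl)-2-hydroxycyclopentan-1-one | COC(OC)C[C@@]1(O)C(=O)CCC1
A3 | alternative 2 | 2-[5-(tert-butyldimethylsilyloxy)-2-(oct-2-yn-1-yl)cyclopent-2-en-1-yl]-2-(4-methoxybenzyloxy)acetic acid (configuration as in the SMILES) | OC(=O)[C@H](OCc1ccc(OC)cc1)[C@@H]2C(CC#CCCCCC)=CC[C@H]2O[Si](C)(C)C(C)(C)C
A4 | alternative 2 | cis-fused iodolactone 6-(tert-butyldimethylsilyloxy)-8-iodo-4-(4-methoxybenzyloxy)-1-(oct-2-yn-1-yl)-2-oxabicyclo[3.3.0]octan-3-one (configuration as in the SMILES) | CCCCCC#CC[C@]12OC(=O)[C@H](OCc3ccc(OC)cc3)[C@H]1[C@H](O[Si](C)(C)C(C)(C)C)C[C@@H]2I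
A5 | alternative 3 | 2-[2-(tert-butyldimethylsilyloxy)-1-(triethylsilyloxy)ethyl]-3-[2-(4-methoxybenzyloxy)ethyl]-3-(triethylsilyloxy)-5-(trimethylsilyl)pent-4-ynal (configuration as in the SMILES) | O=C[C@H]([C@H](CO[Si](C)(C)C(C)(C)C)O[Si](CC)(CC)CC)[C@](CCOCc1ccc(OC)cc1)(O[Si](CC)(CC)CC)C#C[Si](C)(C)C
A6 | alternative 3 | 4-(triethylsilyloxy)-4-[2-(4-methoxybenzyloxy)ethyl]-5-[2-(tert-butyldimethylsilyloxy)-1-(triethylsilyloxy)ethyl]-2-(trimethylsilyl)cyclopent-2-en-1-one (configuration as in the SMILES) | COc1ccc(COCC[C@@]2(O[Si](CC)(CC)CC)C=C([Si](C)(C)C)C(=O)[C@@H]2[C@H](CO[Si](C)(C)C(C)(C)C)O[Si](CC)(CC)CC)cc1
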